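Molar is the unit of the one number I carry here.

| setting | blue | grey | flask |
|---|---|---|---|
| first end groups | 0.12 M | 0.19 M | 0.25 M |
| second end groups | 1 equiv | 1 equiv | 1.00 equiv |
| remark | run made earlier | run made earlier |  |
| time |  |  | 3.0 d |

| run | time / h | first end groups / % | rings / % |
|---|---|---|---|
| blue | 5.00 | 10.0 | 72.3 |
| blue | 15.0 | 10.0 | 72.6 |
| blue | 30.0 | 10.4 | 71.8 |
| blue | 40.0 | 10.2 | 72.7 |
| grey | 3.00 | 13.1 | 63.9 |
| grey | 8.00 | 13.4 | 63.5 |
| grey | 20.0 | 13.3 | 64.0 |
| grey | 40.0 | 13.5 | 63.8 |

(standard deviation of a reading: 0.3 percentage points)

- why nothing more happens at 3.0 d, or that something still does (it is still moving / forward and back rates have come level / all of the first end groups has reacted / the second end groups has run out first)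
- share of the first end groups used up at 3.0 d
- rings at 3.0 d, in percent of the first end groups charged
- over-reaction product at 3.0 d, in percent of the first end groups charged

- what was read earlier has a scatter of 0.3 percentage points, one standard deviation
- the reaction counts as stopped when no species that holds the first end groups changes by six tenths of a point or more over the second half of the time

From the mean readings, the blue run holds rings at 72.4% and first end groups at 10.2%, so over-reaction product is 17.5% by difference, if I count no other form of the first end groups. The grey run holds 63.8%, 13.3% and 22.9%. The selectivity factor, rings over over-reaction product, falls from 4.13 in blue to 2.79 in grey as the charge rises. I read this as a route to over-reaction product with one order more in second end groups than the route to rings. The factor at any moment is then a level divided by the second end groups present, and I replace their falling curve by its mean, which I take as half the charge. That defines the crossover level, the selectivity factor times half the charge: 0.248 M in blue and 0.265 M in grey.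

Holding the grey level gives this flask a factor of 2.12. A power law through both runs gives 2.20. They part. The level climbs 6.85% from blue to grey, more than the 1.71% by which one reading's scatter moves blue over-reaction product, so the held level cheats and I take the power law. Over-reaction product stands to first end groups left as 1.72 on the mean of the blue and grey readings, and holding that ratio in this flask, with the same balance, gives my estimate of rings of 58.2% and over-reaction product of 26.5%.

Rings over the square of what is left, if both ends remain alike, go from 585 /M in blue to 189 /M in grey, a ratio that level rates of a single step from the two ends to rings would hold steady. So I commit to the second end groups running out first.

The forecast differs: forward and back rates have come level, 84.4% used up, 57.4% rings, 27% over-reaction product. Its ground: “The blue and grey runs are flat within scatter, so both had levelled off within a few hours.”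

    first end groups + second end groups → links (k = 0.160 /M/min)
    first end groups + second end groups → rings, rate k2*[first end groups] as long as [second end groups] is above zero (k = 0.0360 /min)
    links ⇌ isomer of the product (K = 1.70, k = 0.290 /min)
    links → over-reaction product (k = 0.0390 /min)
    2 second end groups → self-condensation product (k = 0.0540 /M/min)

This flask gives 84.9% used up, 58.3% rings and 26.7% over-reaction product. The outcome is that the second end groups has run out first, with 0% of that charge left, so second end groups are the limiting reagent. The crossover level of this flask comes to 0.273 M, against 0.265 M read from the grey run, and the neighbour charged with 1.0 M of first end groups reaches 0.343 M. This flask has come to rest: second end groups pass under a fiftieth of their charge at 0.616 h, and by 30.0 d rings have moved 0 percentage points from their value at 3.0 d.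

(All runs stem from a simulated flask with constants of no real substance; the scatter is artificial.)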